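The readings stem from a simulated flask with made-up constants; scatter was added.

A small charge of L, 0.1 mol% of X or 5.00 × 10⁻⁵ M, carries each of these flasks, and we keep the books on X.

all flasks: X 0.050 M; L 0.1 mol%

| charge | D | remark | time |
|---|---|---|---|
| oak | 0.28 equiv | run made earlier |  |
| ash | 0.79 equiv | run made earlier |  |
| blue | 0.500 equiv |  | 30 h |
| violet | 0.750 equiv |  | 30 h |
| ochre | 1.10 equiv |  | 30 h |

| run | time / h | J / % | Q / % | X / % |
|---|---|---|---|---|
| oak | 2.50 | 0.3 | 3.7 | 96.4 |
| oak | 4.00 | 0 | 5.9 | 94.2 |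
| oak | 6.00 | 0 | 9.4 | 90.8 |
| oak | 10.0 | 0 | 14.8 | 84.4 |
| oak | 20.0 | 0 | 29.8 | 70.3 |
| oak | 30.0 | 0.5 | 43.2 | 56.5 |
| ash | 2.50 | 0 | 2.8 | 97.1 |
| ash | 4.00 | 0 | 5.3 | 94.7 |
| ash | 6.00 | 0.6 | 7.2 | 92.6 |
| ash | 10.0 | 0.1 | 13.1 | 85.8 |
| ash | 20.0 | 0.3 | 26.2 | 74.2 |
| ash | 30.0 | 0.2 | 38.9 | 61.2 |

(scatter of a reading: 0.5 percentage points)

* which of these there is most of at the end, counted by the X in it, blue (X / Q / J)
* which of these there is most of at the end, counted by the X in it, violet (X / Q / J)
* which of these there is most of at the end, counted by the X in it, ochre (X / Q / J)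
* how much there is at the end of the one of these that leads, in percent of the X charged: blue
* how much there is at the end of the one of these that leads, in percent of the X charged: violet
* how much there is at the end of the one of these that leads, in percent of the X charged: ochre

The ledger has three entries:

X charged = X left + Q + J

J is a form of the catalyst. If each J holds one X, the entry stands at no more than 0.1 mol% of X, too small for readings with a scatter of 0.5 percentage points to see. We therefore book Q and X left.

Oak reached 43.2% Q on 0.28 equiv of D, so we do not book Q against D one for one. We book it against [L] as charged: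

n = Q / (L charged per X × time)

In oak, n is 14.8 h⁻¹ up to 10.0 h and 14.4 h⁻¹ up to 30.0 h, though X has fallen to 56.5%. The rate is close to zero order in [X]. Ash gives a lower 13.0 h⁻¹, so we draw a straight line in equivalents of D between the two runs. Ochre lies beyond ash, so its value is an extrapolation.

blue: n = 13.8 h⁻¹, Q 41.3%, X 58.7%

violet: n = 13.1 h⁻¹, Q 39.2%, X 60.8%

ochre: n = 12.1 h⁻¹, Q 36.3%, X 63.7%

This n, moles of Q per mole of L charged per hour at the flask's D, is the turnover frequency, and the books close with X ahead in each flask.

The forecast, on the ground that “More D slows the reaction slightly”, also has X leading, at 59%, 61% and 63%, figures slightly different from ours.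

The flasks give X at 57.9% in blue, 60.2% in violet and 63.1% in ochre, with Q at 42.0%, 39.7% and 36.8%.

    X + L ⇌ J (K = 2800 L mol⁻¹, k = 0.600 L mol⁻¹ s⁻¹)
    Z → L + G (k = 0.0340 s⁻¹)
    D + L ⇌ Z (K = 950 L mol⁻¹, k = 1.90 L mol⁻¹ s⁻¹)
    X + L → E (k = 1.20 × 10⁻⁴ L mol⁻¹ s⁻¹)
    J → L + Q (k = 0.00580 s⁻¹)

In violet at 11.3 h, L has a half-life of 0.45 min against X, forward step alone, shorter than the 2.0 min of J by J → L + Q alone, while the ratio of J made to J used up, each step taken net, stands at 1.00. J is the resting state, 62.4% of the catalyst charged at 30.0 h, and that share times the constant of J → L + Q is 13.0 h⁻¹, beside the average 13.2 h⁻¹ of violet and our 13.1 h⁻¹.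

For violet's charge read at 12 h, our 13.1 h⁻¹ gives Q 15.7% and X 84.3%. The computed flask holds Q 15.9% and X 84.1%.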